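**Plan**

1. Numbering follows 7-oxabicyclo[4.1.0]hept-3-en-2-one: C1 epoxide CH, C2 ketone, C3 (bears CH2OAc), C4 vinyl CH, C5 carbinol, C6 epoxide carbon bearing the chain, C1' chain carbinol. The enabling feature is that the six-membered ring carries oxygen on the para-related carbons C2 and C5 and carbon substituents on C3 and C6, so it is a masked 2,5-disubstituted hydroquinone whose two oxygens can be told apart.
2. Retrosynthesis: the C2 ketone comes from a dimethyl ketal, the C5 carbinol from a ketone, and the C1–C6 epoxide from the C1=C6 bond of a quinone monoketal, itself from a p-methoxyphenol. The arene is cut at C4–C5, C1–C2 and C5–C6 into an alkenyl(methoxy)carbene chromium complex (C2, C3, C4 and the CH2O carbon), a terminal alkyne (C1, C6 and the whole chain) and one CO ligand (C5 and its oxygen).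
3. Forward: farnesol → farnesal → ethynyl ketone → (S)-propargylic silyl ether; 2-bromoallyl alcohol → carbene complex. A three-component benzannulation then builds the carbocycle as a phenol, PhI(OAc)2/MeOH dearomatises it, and desilylation, epoxidation, acetylation, C5 reduction and ketal hydrolysis follow.
4. Stereochemistry: C1' from the Midland reduction of the ynone; the C1/C6 epoxide is relayed from C1'–OH by alkoxide-directed nucleophilic epoxidation; C5 from C1'–OH-directed 1,3-anti hydride delivery; both E alkenes come from farnesol.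

Key step: step 8

Remark: (2E,6E)-farnesol, 2-bromoprop-2-en-1-ol, ethynylmagnesium bromide and Cr(CO)6 are taken as commercial; in SMILES of chromium complexes the CO ligands are written as separate components.

**Route**

Step 1
Reactants: 1 (2E,6E)-farnesol
Product: 2 (2E,6E)-farnesal
Conditions: MnO2 (activated, excess), CH2Cl2, rt
Reagents that add atoms: none
Why: Allylic oxidation with MnO2 acts only on the allylic carbinol and should keep the 2E geometry.

Step 2
Reactants: 2 (2E,6E)-farnesal; 3 ethynylmagnesium bromide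
Product: 4 rac-(4E,8E)-5,9,13-trimethyltetradeca-4,8,12-trien-1-yn-3-ol
Conditions: THF, –78 → 0 °C; aq NH4Cl
Reagents that add atoms: none
Why: Grignard 1,2-addition of the alkynyl nucleophile to the enal; the carbinol centre forms racemic and is erased in step 3.

Step 3
Reactants: 4 rac-(4E,8E)-5,9,13-trimethyltetradeca-4,8,12-trien-1-yn-3-ol
Product: 5 (4E,8E)-5,9,13-trimethyltetradeca-4,8,12-trien-1-yn-3-one
Conditions: MnO2 (activated, excess), CH2Cl2, rt
Reagents that add atoms: none
Why: MnO2 oxidation of a carbinol that is both allylic and propargylic should be fast and leave the isolated alkenes untouched.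

Step 4
Reactants: 5 (4E,8E)-5,9,13-trimethyltetradeca-4,8,12-trien-1-yn-3-one
Product: 6 (3S,4E,8E)-5,9,13-trimethyltetradeca-4,8,12-trien-1-yn-3-ol
Conditions: (S)-Alpine-Borane (1.5 equiv), THF, rt; CH3CHO; HOCH2CH2NH2, Et2O
Reagents that add atoms: none
Why: Midland reduction, in which the pinanyl β-hydrogen is transferred through a boat-like six-membered transition state with the slim ethynyl group beside the pinane methyl, so the reagent from (–)-α-pinene should give the 3S carbinol (ethynyl small, trienyl chain large).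

Step 5
Reactants: 6 (3S,4E,8E)-5,9,13-trimethyltetradeca-4,8,12-trien-1-yn-3-ol
Product: 7 tert-butyldimethyl{[(3S,4E,8E)-5,9,13-trimethyltetradeca-4,8,12-trien-1-yn-3-yl]oxy}silane
Conditions: TBSCl, imidazole, DMF, rt
Reagents that add atoms: tert-butyldimethylsilyl chloride (TBSCl), CC(C)(C)[Si](C)(C)Cl
Why: Standard silylation masks the propargylic hydroxyl, which would otherwise trap the ketene intermediate of step 8 as a lactone.

Step 6
Reactants: 8 2-bromoprop-2-en-1-ol
Product: 9 [(2-bromoprop-2-en-1-yl)oxy](tert-butyl)dimethylsilane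
Conditions: TBSCl, imidazole, CH2Cl2, 0 °C → rt
Reagents that add atoms: tert-butyldimethylsilyl chloride (TBSCl), CC(C)(C)[Si](C)(C)Cl
Why: Standard silylation of a primary allylic alcohol gives an ether that tolerates t-BuLi.

Step 7
Reactants: 9 [(2-bromoprop-2-en-1-yl)oxy](tert-butyl)dimethylsilane; 10 Cr(CO)6
Product: 13 pentacarbonyl{methoxy[3-(tert-butyldimethylsilyloxy)prop-1-en-2-yl]carbene}chromium (CO)5Cr=C(OMe)C(=CH2)CH2OTBS, via vinyllithium 11 (not isolated), via lithium acylchromate 12 (not isolated)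
Conditions: t-BuLi (2 equiv), Et2O, –78 °C; Cr(CO)6, Et2O, 0 °C → rt; Me3OBF4, CH2Cl2, 0 °C
Reagents that add atoms: trimethyloxonium tetrafluoroborate (Me3OBF4), C[O+](C)C.F[B-](F)(F)F
Why: Fischer carbene synthesis, in which bromine–lithium exchange gives the vinyllithium, its addition to a CO ligand gives the acylchromate, and O-methylation with the Meerwein salt gives the methoxycarbene of zerovalent chromium.

Step 8
Reactants: 13 alkenyl(methoxy)carbene chromium complex (CO)5Cr=C(OMe)C(=CH2)CH2OTBS; 7 tert-butyldimethyl{[(3S,4E,8E)-5,9,13-trimethyltetradeca-4,8,12-trien-1-yn-3-yl]oxy}silane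
Product: 16 5-{[(tert-butyldimethylsilyl)oxy]methyl}-2-[(1S,2E,6E)-1-[(tert-butyldimethylsilyl)oxy]-3,7,11-trimethyldodeca-2,6,10-trien-1-yl]-4-methoxyphenol, via dienylketene Cr(CO)3 complex 14 (not isolated), via phenol Cr(CO)3 complex 15 (not isolated)
Conditions: THF (0.05 M), 50 °C, Ar; then air, rt
Reagents that add atoms: none
Why: Thermal loss of one CO from 13 lets the alkyne of 7 insert into the Cr=C bond, its CH terminus bonding to the carbene carbon (the C1–C2 bond) and its substituted carbon becoming the new carbene centre; CO then inserts there (the C5–C6 bond) to give the Cr(CO)3-bound dienylketene 14, whose 6π-electrocyclization joins the ketene carbon C5 to the CH2 terminus C4 and, after tautomerization, gives the phenol. The closest known reaction type is the Dötz benzannulation of alkenyl(alkoxy)carbene chromium complexes with terminal alkynes. The six-membered ring is closed by a thermal disrotatory 6π-electrocyclic closure of the metal-templated dienylketene, all six carbons having been assembled on chromium. No new stereocentre is formed, and C1' should pass through these neutral conditions unchanged. The step needs regioselective alkyne insertion, which the terminal alkyne secures because its larger substituent ends next to the CO-derived carbon, and chemoselectivity over the three trisubstituted alkenes of the chain, which should not react with the carbene at 50 °C. It also delivers the two para oxygens differentiated (free OH at C5 from CO, OMe at C2 from the carbene), which fixes the sites of the later ketal, epoxide and carbinol.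

Step 9
Reactants: 16 5-{[(tert-butyldimethylsilyl)oxy]methyl}-2-[(1S,2E,6E)-1-[(tert-butyldimethylsilyl)oxy]-3,7,11-trimethyldodeca-2,6,10-trien-1-yl]-4-methoxyphenol
Product: 17 5-{[(tert-butyldimethylsilyl)oxy]methyl}-2-[(1S,2E,6E)-1-[(tert-butyldimethylsilyl)oxy]-3,7,11-trimethyldodeca-2,6,10-trien-1-yl]-4,4-dimethoxycyclohexa-2,5-dien-1-one
Conditions: PhI(OAc)2 (1.05 equiv), MeOH, 0 °C
Reagents that add atoms: methanol, CO
Why: Oxidative dearomatisation of a p-methoxyphenol, in which methanol adds at the carbon para to the hydroxyl that already bears OMe, so the dimethyl ketal forms only at C2 and C5 becomes the dienone carbonyl.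

Step 10
Reactants: 17 5-{[(tert-butyldimethylsilyl)oxy]methyl}-2-[(1S,2E,6E)-1-[(tert-butyldimethylsilyl)oxy]-3,7,11-trimethyldodeca-2,6,10-trien-1-yl]-4,4-dimethoxycyclohexa-2,5-dien-1-one
Product: 18 5-(hydroxymethyl)-2-[(1S,2E,6E)-1-hydroxy-3,7,11-trimethyldodeca-2,6,10-trien-1-yl]-4,4-dimethoxycyclohexa-2,5-dien-1-one
Conditions: TBAF, AcOH, THF, 0 °C → rt
Reagents that add atoms: none
Why: Fluoride-mediated cleavage of both silyl ethers, buffered with acetic acid to spare the base-sensitive dienone.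

Step 11
Reactants: 18 5-(hydroxymethyl)-2-[(1S,2E,6E)-1-hydroxy-3,7,11-trimethyldodeca-2,6,10-trien-1-yl]-4,4-dimethoxycyclohexa-2,5-dien-1-one
Product: 19 (1R,6S)-3-(hydroxymethyl)-6-[(1S,2E,6E)-1-hydroxy-3,7,11-trimethyldodeca-2,6,10-trien-1-yl]-2,2-dimethoxy-7-oxabicyclo[4.1.0]hept-3-en-5-one
Conditions: Ph3COOH (1.5 equiv), NaN(SiMe3)2 (3 equiv), THF, –78 → –40 °C; aq NH4Cl
Reagents that add atoms: trityl hydroperoxide, OOC(c1ccccc1)(c1ccccc1)c1ccccc1
Why: Weitz–Scheffer (nucleophilic) epoxidation directed by the C1' sodium alkoxide, in which the peroxide attacks the unsubstituted β-carbon C1 and not the fully substituted β-carbon C3 of the other alkene; the alkoxide-bound peroxide is delivered to the face syn to the C1'–O bond while A1,2 strain with the C5 carbonyl places H, not the chain, in the ring plane, which should give the erythro epoxy alcohol with the 1R,6S epoxide.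

Step 12
Reactants: 19 (1R,6S)-3-(hydroxymethyl)-6-[(1S,2E,6E)-1-hydroxy-3,7,11-trimethyldodeca-2,6,10-trien-1-yl]-2,2-dimethoxy-7-oxabicyclo[4.1.0]hept-3-en-5-one
Product: 20 [(1R,6S)-6-[(1S,2E,6E)-1-hydroxy-3,7,11-trimethyldodeca-2,6,10-trien-1-yl]-2,2-dimethoxy-5-oxo-7-oxabicyclo[4.1.0]hept-3-en-3-yl]methyl acetate
Conditions: Ac2O (1.1 equiv), 2,4,6-collidine, CH2Cl2, –20 °C
Reagents that add atoms: acetic anhydride, CC(=O)OC(C)=O
Why: Site-selective acylation, in which the primary allylic hydroxyl should react far faster than the C1' hydroxyl, a secondary carbinol flanked by the quaternary epoxide carbon.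

Step 13
Reactants: 20 [(1R,6S)-6-[(1S,2E,6E)-1-hydroxy-3,7,11-trimethyldodeca-2,6,10-trien-1-yl]-2,2-dimethoxy-5-oxo-7-oxabicyclo[4.1.0]hept-3-en-3-yl]methyl acetate
Product: 21 [(1R,5S,6R)-5-hydroxy-6-[(1S,2E,6E)-1-hydroxy-3,7,11-trimethyldodeca-2,6,10-trien-1-yl]-2,2-dimethoxy-7-oxabicyclo[4.1.0]hept-3-en-3-yl]methyl acetate
Conditions: Me4NBH(OAc)3 (5 equiv), MeCN/AcOH (1:1), –30 °C
Reagents that add atoms: none
Why: Evans–Saksena hydroxyl-directed reduction, in which the acetoxyborohydride bound to the C1' oxygen delivers hydride to C5 through a chair transition state with the trienyl chain equatorial, that is to the carbonyl face on the side of the epoxide oxygen, giving the 1,3-anti diol with the 5S hydroxyl trans to the epoxide by 1,2-reduction only and leaving the acetate untouched.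

Step 14
Reactants: 21 [(1R,5S,6R)-5-hydroxy-6-[(1S,2E,6E)-1-hydroxy-3,7,11-trimethyldodeca-2,6,10-trien-1-yl]-2,2-dimethoxy-7-oxabicyclo[4.1.0]hept-3-en-3-yl]methyl acetate
Product: 22 [(1R,5S,6R)-5-hydroxy-6-[(1S,2E,6E)-1-hydroxy-3,7,11-trimethyldodeca-2,6,10-trien-1-yl]-2-oxo-7-oxabicyclo[4.1.0]hept-3-en-3-yl]methyl acetate (target)
Conditions: CF3CO2H, CH2Cl2/H2O (10:1), 0 °C, short reaction time
Reagents that add atoms: water, O
Why: Acid-catalysed hydrolysis of the allylic dimethyl ketal through the oxocarbenium ion stabilised by the C3=C4 alkene should unveil the C2 ketone at 0 °C without opening the epoxide or cleaving the acetate.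

**Compound list**

1 | (2E,6E)-3,7,11-trimethyldodeca-2,6,10-trien-1-ol, (2E,6E)-farnesol | OC/C=C(\C)CC/C=C(\C)CCC=C(C)C | starting material
2 | (2E,6E)-3,7,11-trimethyldodeca-2,6,10-trienal, (2E,6E)-farnesal | O=C/C=C(\C)CC/C=C(\C)CCC=C(C)C | intermediate
3 | ethynylmagnesium bromide | C#C[Mg]Br | starting material
4 | rac-(4E,8E)-5,9,13-trimethyltetradeca-4,8,12-trien-1-yn-3-ol | C#CC(O)/C=C(\C)CC/C=C(\C)CCC=C(C)C | intermediate
5 | (4E,8E)-5,9,13-trimethyltetradeca-4,8,12-trien-1-yn-3-one | C#CC(=O)/C=C(\C)CC/C=C(\C)CCC=C(C)C | intermediate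
6 | (3S,4E,8E)-5,9,13-trimethyltetradeca-4,8,12-trien-1-yn-3-ol | C#C[C@@H](O)/C=C(\C)CC/C=C(\C)CCC=C(C)C | intermediate
7 | tert-butyldimethyl{[(3S,4E,8E)-5,9,13-trimethyltetradeca-4,8,12-trien-1-yn-3-yl]oxy}silane | C#C[C@@H](O[Si](C)(C)C(C)(C)C)/C=C(\C)CC/C=C(\C)CCC=C(C)C | intermediate
8 | 2-bromoprop-2-en-1-ol | OCC(Br)=C | starting material
9 | [(2-bromoprop-2-en-1-yl)oxy](tert-butyl)dimethylsilane | C=C(Br)CO[Si](C)(C)C(C)(C)C | intermediate
10 | Cr(CO)6, hexacarbonylchromium | [Cr].[C-]#[O+].[C-]#[O+].[C-]#[O+].[C-]#[O+].[C-]#[O+].[C-]#[O+] | starting material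
11 | {3-[(tert-butyldimethylsilyl)oxy]prop-1-en-2-yl}lithium | [Li]C(=C)CO[Si](C)(C)C(C)(C)C | intermediate (not isolated)
12 | lithium acylchromate Li[(CO)5Cr–C(=O)C(=CH2)CH2OTBS] | [Li+].[O-]C(=[Cr])C(=C)CO[Si](C)(C)C(C)(C)C.[C-]#[O+].[C-]#[O+].[C-]#[O+].[C-]#[O+].[C-]#[O+] | intermediate (not isolated)
13 | pentacarbonyl{methoxy[3-(tert-butyldimethylsilyloxy)prop-1-en-2-yl]carbene}chromium, (CO)5Cr=C(OMe)C(=CH2)CH2OTBS | COC(=[Cr])C(=C)CO[Si](C)(C)C(C)(C)C.[C-]#[O+].[C-]#[O+].[C-]#[O+].[C-]#[O+].[C-]#[O+] | intermediate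
14 | Cr(CO)3-bound dienylketene O=C=C(R)–CH=C(OMe)–C(=CH2)CH2OTBS (R = the 1'-silyloxy trienyl chain) | O=C=C([C@@H](O[Si](C)(C)C(C)(C)C)/C=C(\C)CC/C=C(\C)CCC=C(C)C)/C=C(/OC)C(=C)CO[Si](C)(C)C(C)(C)C.[Cr].[C-]#[O+].[C-]#[O+].[C-]#[O+] | intermediate (not isolated)
15 | Cr(CO)3 complex of phenol 16 | COc1cc([C@@H](O[Si](C)(C)C(C)(C)C)/C=C(\C)CC/C=C(\C)CCC=C(C)C)c(O)cc1CO[Si](C)(C)C(C)(C)C.[Cr].[C-]#[O+].[C-]#[O+].[C-]#[O+] | intermediate (not isolated)
16 | 5-{[(tert-butyldimethylsilyl)oxy]methyl}-2-[(1S,2E,6E)-1-[(tert-butyldimethylsilyl)oxy]-3,7,11-trimethyldodeca-2,6,10-trien-1-yl]-4-methoxyphenol | COc1cc([C@@H](O[Si](C)(C)C(C)(C)C)/C=C(\C)CC/C=C(\C)CCC=C(C)C)c(O)cc1CO[Si](C)(C)C(C)(C)C | intermediate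
17 | 5-{[(tert-butyldimethylsilyl)oxy]methyl}-2-[(1S,2E,6E)-1-[(tert-butyldimethylsilyl)oxy]-3,7,11-trimethyldodeca-2,6,10-trien-1-yl]-4,4-dimethoxycyclohexa-2,5-dien-1-one | COC1(OC)C=C([C@@H](O[Si](C)(C)C(C)(C)C)/C=C(\C)CC/C=C(\C)CCC=C(C)C)C(=O)C=C1CO[Si](C)(C)C(C)(C)C | intermediate
18 | 5-(hydroxymethyl)-2-[(1S,2E,6E)-1-hydroxy-3,7,11-trimethyldodeca-2,6,10-trien-1-yl]-4,4-dimethoxycyclohexa-2,5-dien-1-one | COC1(OC)C=C([C@@H](O)/C=C(\C)CC/C=C(\C)CCC=C(C)C)C(=O)C=C1CO | intermediate
19 | (1R,6S)-3-(hydroxymethyl)-6-[(1S,2E,6E)-1-hydroxy-3,7,11-trimethyldodeca-2,6,10-trien-1-yl]-2,2-dimethoxy-7-oxabicyclo[4.1.0]hept-3-en-5-one | OCC1=CC(=O)[C@@]2([C@@H](O)/C=C(\C)CC/C=C(\C)CCC=C(C)C)O[C@H]2C1(OC)OC | intermediate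
20 | [(1R,6S)-6-[(1S,2E,6E)-1-hydroxy-3,7,11-trimethyldodeca-2,6,10-trien-1-yl]-2,2-dimethoxy-5-oxo-7-oxabicyclo[4.1.0]hept-3-en-3-yl]methyl acetate | CC(=O)OCC1=CC(=O)[C@@]2([C@@H](O)/C=C(\C)CC/C=C(\C)CCC=C(C)C)O[C@H]2C1(OC)OC | intermediate
21 | [(1R,5S,6R)-5-hydroxy-6-[(1S,2E,6E)-1-hydroxy-3,7,11-trimethyldodeca-2,6,10-trien-1-yl]-2,2-dimethoxy-7-oxabicyclo[4.1.0]hept-3-en-3-yl]methyl acetate | CC(=O)OCC1=C[C@H](O)[C@@]2([C@@H](O)/C=C(\C)CC/C=C(\C)CCC=C(C)C)O[C@H]2C1(OC)OC | intermediate
22 | [(1R,5S,6R)-5-hydroxy-6-[(1S,2E,6E)-1-hydroxy-3,7,11-trimethyldodeca-2,6,10-trien-1-yl]-2-oxo-7-oxabicyclo[4.1.0]hept-3-en-3-yl]methyl acetate | CC(=O)OCC1=C[C@H](O)[C@@]2([C@@H](O)/C=C(\C)CC/C=C(\C)CCC=C(C)C)O[C@H]2C1=O | target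

**Count and risks**

Total step count: 14. Longest linear sequence: 12 steps (steps 1–5, then 8–14).

Steps most likely to fail:

1. Step 11. The alkoxide-directed oxygen delivery may show poor facial selectivity, or attack may be diverted to the other enone arm. The fallback sets out from 17 and comes back at 19, and moves stereocontrol from the substrate alkoxide to an external chiral catalyst. The bis-silyl ether 17 is epoxidised under cinchona phase-transfer conditions (t-BuOOH, aq NaOH, toluene, 0 °C, N-benzylcinchonidinium chloride or its pseudoenantiomeric cinchoninium salt, whichever is matched with C1'). This should give (1R,6R)-3-{[(tert-butyldimethylsilyl)oxy]methyl}-6-[(1S,2E,6E)-1-[(tert-butyldimethylsilyl)oxy]-3,7,11-trimethyldodeca-2,6,10-trien-1-yl]-2,2-dimethoxy-7-oxabicyclo[4.1.0]hept-3-en-5-one F1. Desilylation with TBAF/AcOH in THF then gives 19.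

2. Step 8. Alkyne insertion of the branched propargylic ether may be slow, so that the carbene complex decays, or the metal-bound vinylketene may close to a four- or five-membered ring instead of the six-membered one. The fallback sets out from 2 and comes back at 18; it takes the ring from a commercial arene and forms the C6–C1' bond instead. 5-Hydroxy-2-methoxybenzaldehyde F2 is reduced (NaBH4, MeOH) to 3-(hydroxymethyl)-4-methoxyphenol F3. Oxidation with PhI(OAc)2 in MeOH gives 3-(hydroxymethyl)-4,4-dimethoxycyclohexa-2,5-dien-1-one F4. Iodine–pyridine α-iodination, which starts by pyridine addition at the unsubstituted β-carbon, gives 5-(hydroxymethyl)-2-iodo-4,4-dimethoxycyclohexa-2,5-dien-1-one F5. An asymmetric Nozaki–Hiyama–Kishi coupling of F5 with farnesal 2 (CrCl2, catalytic NiCl2, chiral sulfonamide ligand chosen for the 1'S carbinol, THF) should give 18.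

3. Step 13. The directed hydride delivery may show weak face selectivity, or the ketal or epoxide may suffer in acetic acid. The fallback sets out from 19 and comes back at 21; it reduces before acetylation and uses an aluminium hydride bound to the epoxide oxygen. Treatment of 19 with i-Bu2AlH (THF, –78 °C) should deliver hydride to C5 from the epoxide face, which is also the face away from the C6 side chain. This gives (1R,5S,6R)-3-(hydroxymethyl)-6-[(1S,2E,6E)-1-hydroxy-3,7,11-trimethyldodeca-2,6,10-trien-1-yl]-2,2-dimethoxy-7-oxabicyclo[4.1.0]hept-3-en-5-ol F6. Selective acetylation of its primary hydroxyl (Ac2O, 2,4,6-collidine, CH2Cl2, –20 °C) gives 21.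

Further compounds
F1 | step 11 | (1R,6R)-3-{[(tert-butyldimethylsilyl)oxy]methyl}-6-[(1S,2E,6E)-1-[(tert-butyldimethylsilyl)oxy]-3,7,11-trimethyldodeca-2,6,10-trien-1-yl]-2,2-dimethoxy-7-oxabicyclo[4.1.0]hept-3-en-5-one | CC(C)(C)[Si](C)(C)OCC1=CC(=O)[C@@]2([C@@H](O[Si](C)(C)C(C)(C)C)/C=C(\C)CC/C=C(\C)CCC=C(C)C)O[C@H]2C1(OC)OC
F2 | step 8 | 5-hydroxy-2-methoxybenzaldehyde | COc1ccc(O)cc1C=O
F3 | step 8 | 3-(hydroxymethyl)-4-methoxyphenol | COc1ccc(O)cc1CO
F4 | step 8 | 3-(hydroxymethyl)-4,4-dimethoxycyclohexa-2,5-dien-1-one | COC1(OC)C=CC(=O)C=C1CO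
F5 | step 8 | 5-(hydroxymethyl)-2-iodo-4,4-dimethoxycyclohexa-2,5-dien-1-one | COC1(OC)C=C(I)C(=O)C=C1CO
F6 | step 13 | (1R,5S,6R)-3-(hydroxymethyl)-6-[(1S,2E,6E)-1-hydroxy-3,7,11-trimethyldodeca-2,6,10-trien-1-yl]-2,2-dimethoxy-7-oxabicyclo[4.1.0]hept-3-en-5-ol | OCC1=C[C@H](O)[C@@]2([C@@H](O)/C=C(\C)CC/C=C(\C)CCC=C(C)C)O[C@H]2C1(OC)OC
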